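**Retrosynthetic overview**
- The quinone comes last, by Fremy oxidation at the free para position of a 2-alkyl-6-methoxyphenol. The phenol travels as a MOM ether and the side-chain OH is acetylated before it is unmasked.
- Key disconnection ArCH2–CH(O)C11H23: the carbinol carbon is used as a sparteine-complexed α-oxygenated carbanion (lithiated dodecyl 2,4,6-triisopropylbenzoate). It is joined to the benzylic carbon of a benzylboronic ester by a 1,2-metallate shift, and C–B oxidation gives the (R)-alcohol directly.
- The benzylboronic ester comes from ortho-lithiated MOM-guaiacol and BrCH2Bpin. Both carbons joined in the key step therefore start as acceptor-type carbons (an O–CH2 and a Br–CH2).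
- No ring is built: the only carbocycle is that of guaiacol, and it becomes the quinone in the final step.

Assumption: the stereocentre in the SMILES is (R) (OAc > CH2-quinonyl > undecyl > H); (−)-sparteine, BrCH2Bpin and Fremy's salt are taken as commercially available.

**Route**

Step 1
Reactants: 1 guaiacol (2-methoxyphenol)
Product: 2 1-methoxy-2-(methoxymethoxy)benzene
Conditions: MOMCl, iPr2NEt, CH2Cl2, 0 °C to rt
Reagents that add atoms: chloromethyl methyl ether, COCCl
Why: Williamson-type O-alkylation (MOM protection) masks the acidic phenol for the organolithium steps and installs the stronger ortho-directing group needed in step 2.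

Step 2
Reactants: 2 1-methoxy-2-(methoxymethoxy)benzene; 3 2-(bromomethyl)-4,4,5,5-tetramethyl-1,3,2-dioxaborolane (BrCH2Bpin)
Product: 6 2-{[3-methoxy-2-(methoxymethoxy)phenyl]methyl}-4,4,5,5-tetramethyl-1,3,2-dioxaborolane, via aryllithium 4 (not isolated), via bromomethyl boronate complex 5 (not isolated)
Conditions: n-BuLi, TMEDA, THF, 0 °C, 1 h; then 3, −78 °C to rt, 12 h
Reagents that add atoms: none
Why: Directed ortho-metalation occurs next to the chelating OMOM group rather than next to OMe, and the aryllithium adds to boron of 3 to give an ate complex whose aryl group shifts 1,2 with loss of bromide (Matteson homologation), which puts in the benzylic CH2.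

Step 3
Reactants: 7 1-bromododecane
Product: 8 dodecyl 2,4,6-triisopropylbenzoate
Conditions: 2,4,6-triisopropylbenzoic acid, K2CO3, DMF, 60 °C
Reagents that add atoms: 2,4,6-triisopropylbenzoic acid, CC(C)c1cc(C(C)C)c(C(O)=O)c(C(C)C)c1
Why: SN2 O-alkylation of the carboxylate by a primary bromide gives the hindered ester, whose carbonyl is shielded from s-BuLi and whose oxygen directs and stabilises α-lithiation in step 4.

Step 4
Reactants: 8 dodecyl 2,4,6-triisopropylbenzoate; 6 2-{[3-methoxy-2-(methoxymethoxy)phenyl]methyl}-4,4,5,5-tetramethyl-1,3,2-dioxaborolane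
Product: 12 (2R)-1-[3-methoxy-2-(methoxymethoxy)phenyl]tridecan-2-ol, via lithiated benzoate 9 (not isolated), via boronate complex 10 (not isolated), via secondary boronic ester 11 (not isolated)
Conditions: 8 (1.3 equiv), s-BuLi, (−)-sparteine, Et2O, −78 °C, 5 h; then 6, −78 °C, 1 h, then 35 °C, 3 h; then NaOH aq, H2O2, THF, 0 °C to rt
Reagents that add atoms: hydrogen peroxide, OO
Why: Sparteine-mediated asymmetric deprotonation (Hoppe/Beak) removes the pro-S hydrogen to give a configurationally stable (S)-α-oxygenated carbanion, i.e. the carbinol carbon in reversed polarity, which adds to boron of 6 with retention, after which the benzyl group shifts 1,2 with inversion and expulsion of the benzoate (lithiation–borylation, Matteson-type 1,2-metallate rearrangement) and stereoretentive C–B oxidation delivers the (R)-alcohol.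

Step 5
Reactants: 12 (2R)-1-[3-methoxy-2-(methoxymethoxy)phenyl]tridecan-2-ol
Product: 13 (2R)-1-[3-methoxy-2-(methoxymethoxy)phenyl]tridecan-2-yl acetate
Conditions: Ac2O, pyridine, DMAP (cat.), CH2Cl2, rt
Reagents that add atoms: acetic anhydride, CC(=O)OC(C)=O
Why: DMAP-catalysed O-acylation of the only free hydroxyl does not touch the C–O bond, so the (R) centre is kept.

Step 6
Reactants: 13 (2R)-1-[3-methoxy-2-(methoxymethoxy)phenyl]tridecan-2-yl acetate
Product: 14 (2R)-1-(2-hydroxy-3-methoxyphenyl)tridecan-2-yl acetate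
Conditions: ZnBr2, n-PrSH, CH2Cl2, 0 °C to rt, 15 min
Reagents that add atoms: none
Why: Lewis acid-assisted acetal cleavage with the thiol trapping the methoxymethyl cation removes the aryl MOM group within minutes under non-hydrolytic conditions, so the secondary acetate and the electron-rich ring are left alone.

Step 7
Reactants: 14 (2R)-1-(2-hydroxy-3-methoxyphenyl)tridecan-2-yl acetate
Product: 15 (2R)-1-(5-methoxy-3,6-dioxocyclohexa-1,4-dien-1-yl)tridecan-2-yl acetate
Conditions: Fremy's salt (KO3S)2NO (2.5 equiv), KH2PO4 aq, acetone/H2O, rt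
Reagents that add atoms: potassium nitrosodisulfonate (Fremy's salt), [K+].[K+].[O]N(S([O-])(=O)=O)S([O-])(=O)=O
Why: Teuber oxidation: the phenoxyl radical is trapped by a second nitroxyl at the free para position and loss of imidodisulfonate gives the para-quinone, both ortho positions being blocked, while the near-neutral buffer spares the acetate and the stereocentre.

**Compound list**
1 | guaiacol (2-methoxyphenol) | COc1ccccc1O | starting material
2 | 1-methoxy-2-(methoxymethoxy)benzene | COCOc1ccccc1OC | intermediate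
3 | 2-(bromomethyl)-4,4,5,5-tetramethyl-1,3,2-dioxaborolane (BrCH2Bpin) | BrCB1OC(C)(C)C(C)(C)O1 | starting material
4 | [3-methoxy-2-(methoxymethoxy)phenyl]lithium | [Li]c1cccc(OC)c1OCOC | intermediate
5 | lithium (bromomethyl)[3-methoxy-2-(methoxymethoxy)phenyl](pinacolato)borate | [Li+].BrC[B-]1(c2cccc(OC)c2OCOC)OC(C)(C)C(C)(C)O1 | intermediate
6 | 2-{[3-methoxy-2-(methoxymethoxy)phenyl]methyl}-4,4,5,5-tetramethyl-1,3,2-dioxaborolane | COCOc1c(OC)cccc1CB1OC(C)(C)C(C)(C)O1 | intermediate
7 | 1-bromododecane | CCCCCCCCCCCCBr | starting material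
8 | dodecyl 2,4,6-triisopropylbenzoate | CCCCCCCCCCCCOC(=O)c1c(C(C)C)cc(C(C)C)cc1C(C)C | intermediate
9 | (1S)-1-lithiododecyl 2,4,6-triisopropylbenzoate (as its (−)-sparteine complex) | CCCCCCCCCCC[C@H]([Li])OC(=O)c1c(C(C)C)cc(C(C)C)cc1C(C)C | intermediate
10 | lithium [(1S)-1-(2,4,6-triisopropylbenzoyloxy)dodecyl]{[3-methoxy-2-(methoxymethoxy)phenyl]methyl}(pinacolato)borate | CCCCCCCCCCC[C@H]([B-]1(Cc2cccc(OC)c2OCOC)OC(C)(C)C(C)(C)O1)OC(=O)c1c(C(C)C)cc(C(C)C)cc1C(C)C.[Li+] | intermediate
11 | 2-{(2R)-1-[3-methoxy-2-(methoxymethoxy)phenyl]tridecan-2-yl}-4,4,5,5-tetramethyl-1,3,2-dioxaborolane | CCCCCCCCCCC[C@H](Cc1cccc(OC)c1OCOC)B1OC(C)(C)C(C)(C)O1 | intermediate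
12 | (2R)-1-[3-methoxy-2-(methoxymethoxy)phenyl]tridecan-2-ol | CCCCCCCCCCC[C@H](Cc1cccc(OC)c1OCOC)O | intermediate
13 | (2R)-1-[3-methoxy-2-(methoxymethoxy)phenyl]tridecan-2-yl acetate | CCCCCCCCCCC[C@H](Cc1cccc(OC)c1OCOC)OC(C)=O | intermediate
14 | (2R)-1-(2-hydroxy-3-methoxyphenyl)tridecan-2-yl acetate | CCCCCCCCCCC[C@H](Cc1cccc(OC)c1O)OC(C)=O | intermediate
15 | (2R)-1-(5-methoxy-3,6-dioxocyclohexa-1,4-dien-1-yl)tridecan-2-yl acetate | CCCCCCCCCCC[C@H](CC1=CC(=O)C=C(OC)C1=O)OC(C)=O | target

**Step count**
Total: 7 steps. Longest linear sequence: 6 steps (steps 1, 2, 4, 5, 6, 7 from guaiacol); step 3 is a one-step side branch.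

**Steps most likely to fail and fallbacks**

Step 4 (key step). Risks are benzylic deprotonation of 6 by the lithiated benzoate instead of addition to boron, an incomplete 1,2-shift, and erosion of the enantiomer ratio. The fallback makes the same C–C bond in normal polarity. Compound 2 is lithiated to 4 as in step 2, and 4 opens (2R)-2-undecyloxirane F1 at its terminal carbon (BF3·OEt2, THF, −78 °C). F1 is obtained from commercial racemic 1,2-epoxytridecane by Jacobsen hydrolytic kinetic resolution with (R,R)-(salen)Co(OAc) and 0.55 equiv H2O. The opening gives 12 directly, with the stereocentre carried in from the epoxide. This fallback sets out from 2 and returns to the route at 12.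

Step 2. Risks are bromine–lithium exchange or double addition when 4 meets 3, and a sluggish aryl shift. The fallback swaps the roles of the partners. Aryllithium 4 (from 2) is quenched with 2-isopropoxy-4,4,5,5-tetramethyl-1,3,2-dioxaborolane to give 2-[3-methoxy-2-(methoxymethoxy)phenyl]-4,4,5,5-tetramethyl-1,3,2-dioxaborolane F2. F2 is then homologated with chloromethyllithium F3, made in the flask from BrCH2Cl and n-BuLi (THF, −78 °C to rt), to give 6. This fallback sets out from 2 and returns at 6.

Step 7. Risks are oxidative coupling or a low yield of the sensitive quinone with Fremy's salt. The fallback installs the para oxygen before the phenol is unmasked. Compound 13 undergoes sterically controlled C–H borylation at the only ring position without an ortho neighbour ([Ir(OMe)(cod)]2, 4,4′-di-tert-butyl-2,2′-bipyridine, B2pin2, THF, 80 °C). This gives (2R)-1-[3-methoxy-2-(methoxymethoxy)-5-(4,4,5,5-tetramethyl-1,3,2-dioxaborolan-2-yl)phenyl]tridecan-2-yl acetate F4. NaBO3·4H2O in THF/H2O converts it into (2R)-1-[5-hydroxy-3-methoxy-2-(methoxymethoxy)phenyl]tridecan-2-yl acetate F5. (NH4)2Ce(NO3)6 in MeCN/H2O at 0 °C then oxidises this para-alkoxyphenol to 15 with loss of the MOM group. This fallback sets out from 13 and returns at 15.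

**Further compounds**
F1 | step 4 | (2R)-2-undecyloxirane | CCCCCCCCCCC[C@@H]1CO1
F2 | step 2 | 2-[3-methoxy-2-(methoxymethoxy)phenyl]-4,4,5,5-tetramethyl-1,3,2-dioxaborolane | COCOc1c(OC)cccc1B1OC(C)(C)C(C)(C)O1
F3 | step 2 | chloromethyllithium | [Li]CCl
F4 | step 7 | (2R)-1-[3-methoxy-2-(methoxymethoxy)-5-(4,4,5,5-tetramethyl-1,3,2-dioxaborolan-2-yl)phenyl]tridecan-2-yl acetate | CCCCCCCCCCC[C@H](Cc1cc(B2OC(C)(C)C(C)(C)O2)cc(OC)c1OCOC)OC(C)=O
F5 | step 7 | (2R)-1-[5-hydroxy-3-methoxy-2-(methoxymethoxy)phenyl]tridecan-2-yl acetate | CCCCCCCCCCC[C@H](Cc1cc(O)cc(OC)c1OCOC)OC(C)=O
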